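The 1,5-diazocan-2-one ring is traced back to an azetidin-2-one. Lactam nitrogen N1 of the eight-membered ring joins three groups: bridge carbon C8, carbonyl C2 and the benzamidobutyl chain. The chain's own primary amine can therefore become N1. Its partner is (S)-4-phenylazetidin-2-one carrying a 3-oxopropyl group on nitrogen, made from (S)-β-phenylalanine. In one operation reductive amination forms N1–C8, and the new secondary amine, held three carbons from the azetidinone nitrogen, captures the strained acyl carbon (N1–C2) while the old amide bond breaks, so four ring atoms become eight. C4 keeps its C–N bond and its (S) configuration. Methylation of N5 completes the target.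

Key step: step 4

Remark: N-(4-aminobutyl)benzamide is taken as a purchasable free base, and the descriptor at the benzylic carbon is (S) in every compound because the priority order N > phenyl > CH2 > H never changes.

Step 1
Reactants: 1 (S)-3-amino-3-phenylpropanoic acid
Product: 3 (S)-4-phenylazetidin-2-one, via S-pyridyl thioester 2 (not isolated)
Conditions: PPh3 (1.2 equiv), 2,2'-dipyridyl disulfide (1.2 equiv), MeCN (0.01 M), reflux
Reagents that add atoms: none
Why: Mukaiyama oxidation–reduction condensation: the thiophosphonium salt formed from PPh3 and the disulfide turns the carboxylate into thioester 2, whose free amine closes the ring by 4-exo-trig acylation under high dilution that disfavours oligomerisation, and the benzylic stereocentre is a spectator, so (S)-C3 of 1 becomes (S)-C4 of 3.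

Step 2
Reactants: 3 (S)-4-phenylazetidin-2-one; 4 3-bromo-1,1-dimethoxypropane
Product: 5 (S)-1-(3,3-dimethoxypropyl)-4-phenylazetidin-2-one
Conditions: powdered KOH, n-Bu4NBr (cat.), THF, 0 °C to rt
Reagents that add atoms: none
Why: Solid–liquid phase-transfer N-alkylation (SN2), the standard way to alkylate NH azetidinones: only the N–H is acidic enough for KOH, C4–H is not, so the configuration holds, and the acyclic dimethyl acetal is preferred to a cyclic dioxolane because it can be removed later with much weaker acid.

Step 3
Reactants: 5 (S)-1-(3,3-dimethoxypropyl)-4-phenylazetidin-2-one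
Product: 6 (S)-3-(2-oxo-4-phenylazetidin-1-yl)propanal
Conditions: Amberlyst-15, acetone–H2O (20:1), rt; filter, concentrate below 30 °C, use at once
Reagents that add atoms: water, O
Why: Acid-catalysed acetal hydrolysis on a sulfonic acid resin: the open-chain acetal ionises much faster than a monocyclic N-alkyl β-lactam is opened by dilute acid, and removal of the resin by filtration spares the β-amido aldehyde a basic aqueous work-up that could trigger retro-Michael loss of acrolein.

Step 4
Reactants: 6 (S)-3-(2-oxo-4-phenylazetidin-1-yl)propanal; 7 N-(4-aminobutyl)benzamide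
Product: 11 N-{4-[(4S)-2-oxo-4-phenyl-1,5-diazocan-1-yl]butyl}benzamide, via aldimine 8 (not isolated), via amino-azetidinone 9 (not isolated), via bicyclic carbinolamine 10 (not isolated)
Conditions: 7 (1.5 equiv), 4 Å MS, ClCH2CH2Cl, rt; NaBH(OAc)3, 0 °C to rt; aq. K2CO3 wash; crude free base, PhMe (0.05 M), 80–110 °C
Reagents that add atoms: none
Why: The primary amine of 7 condenses with aldehyde 6 to aldimine 8, and hydride transfer from NaBH(OAc)3 gives secondary amine 9, which forms the N1–C8 bond (reductive amination). After the acetate salt is neutralised and the solution is warmed, this nitrogen adds to the azetidinone carbonyl in a 6-exo-trig closure to the 1,5-diazabicyclo[4.2.0]octane carbinolamine 10, which collapses by cleaving the shared ring-fusion C–N bond, so the eight-membered ring arises by a four-atom ring expansion and not by a direct medium-ring cyclisation. The closest known reaction type is the transamidative ring expansion of N-(3-aminopropyl)azetidin-2-ones to 1,5-diazocan-2-ones, driven by loss of β-lactam strain and by the better amide resonance of the larger lactam. No lasting stereocentre is created: the carbinolamine carbon returns to sp2, and C4 keeps all four of its bonds, so it stays (S). Mono-alkylation is secured by forming the imine completely with an excess of 7 before the hydride is added, so that neither 9 nor the N5–H of 11 meets free aldehyde; the acyl transfer stays intramolecular because of the six-membered transition state and the dilution, and the benzamide N–H is not nucleophilic. A hydride is used in place of H2/Pd because the benzylic N–C4 bond of 4-arylazetidinones is prone to hydrogenolysis.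

Step 5
Reactants: 11 N-{4-[(4S)-2-oxo-4-phenyl-1,5-diazocan-1-yl]butyl}benzamide
Product: 13 N-{4-[(4S)-5-methyl-2-oxo-4-phenyl-1,5-diazocan-1-yl]butyl}benzamide, via methyleneiminium ion 12 (not isolated)
Conditions: 37% aq. CH2O, NaBH(OAc)3, ClCH2CH2Cl, rt
Reagents that add atoms: formaldehyde, C=O
Why: Reductive amination with formaldehyde: N5 is the only basic nitrogen, its iminium ion 12 is reduced by the acetoxyborohydride at room temperature, the lactam and the benzamide are inert, over-alkylation to an ammonium salt cannot occur, and C4 is untouched.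

Compound list
1 | (S)-3-amino-3-phenylpropanoic acid | N[C@@H](CC(=O)O)c1ccccc1 | starting material
2 | S-(pyridin-2-yl) (S)-3-amino-3-phenylpropanethioate | N[C@@H](CC(=O)Sc1ccccn1)c1ccccc1 | intermediate
3 | (S)-4-phenylazetidin-2-one | O=C1C[C@@H](c2ccccc2)N1 | intermediate
4 | 3-bromo-1,1-dimethoxypropane | COC(CCBr)OC | starting material
5 | (S)-1-(3,3-dimethoxypropyl)-4-phenylazetidin-2-one | COC(CCN1C(=O)C[C@H]1c1ccccc1)OC | intermediate
6 | (S)-3-(2-oxo-4-phenylazetidin-1-yl)propanal | O=CCCN1C(=O)C[C@H]1c1ccccc1 | intermediate
7 | N-(4-aminobutyl)benzamide | NCCCCNC(=O)c1ccccc1 | starting material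
8 | N-{4-[(E)-{3-[(4S)-2-oxo-4-phenylazetidin-1-yl]propylidene}amino]butyl}benzamide | O=C1C[C@@H](c2ccccc2)N1CC/C=N/CCCCNC(=O)c1ccccc1 | intermediate
9 | N-[4-({3-[(4S)-2-oxo-4-phenylazetidin-1-yl]propyl}amino)butyl]benzamide | O=C1C[C@@H](c2ccccc2)N1CCCNCCCCNC(=O)c1ccccc1 | intermediate
10 | N-{4-[(8S)-6-hydroxy-8-phenyl-1,5-diazabicyclo[4.2.0]octan-5-yl]butyl}benzamide (C6 transient, configuration not defined) | OC12C[C@@H](c3ccccc3)N1CCCN2CCCCNC(=O)c1ccccc1 | intermediate
11 | N-{4-[(4S)-2-oxo-4-phenyl-1,5-diazocan-1-yl]butyl}benzamide | O=C1C[C@@H](c2ccccc2)NCCCN1CCCCNC(=O)c1ccccc1 | intermediate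
12 | (4S)-1-(4-benzamidobutyl)-5-methylidene-2-oxo-4-phenyl-1,5-diazocan-5-ium acetate | C=[N+]1CCCN(CCCCNC(=O)c2ccccc2)C(=O)C[C@H]1c1ccccc1.CC(=O)[O-] | intermediate
13 | N-{4-[(4S)-5-methyl-2-oxo-4-phenyl-1,5-diazocan-1-yl]butyl}benzamide | CN1CCCN(CCCCNC(=O)c2ccccc2)C(=O)C[C@H]1c1ccccc1 | target

Total step count: 5. Longest linear sequence: 5 (1 → 3 → 5 → 6 → 11 → 13).

Steps most likely to fail

Step 4.
- **What may go wrong:** The primary amine may be alkylated twice. The azetidinone may be lost by β-elimination from the enamine tautomer of the imine. The acyl transfer by the hindered secondary amine may be too slow to outrun intermolecular aminolysis.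
- **Fallback:** It sets out from 3 and comes back at 13, and it separates ring expansion from side-chain attachment. Compound 3 is N-alkylated with 1-bromo-3-chloropropane (KOH, n-Bu4NBr, THF) to (S)-1-(3-chloropropyl)-4-phenylazetidin-2-one F1. Liquid ammonia in a sealed vessel at room temperature displaces chloride to give (S)-1-(3-aminopropyl)-4-phenylazetidin-2-one F2. Its unhindered primary amine should expand the ring in the same pot to (S)-4-phenyl-1,5-diazocan-2-one F3. Formaldehyde and NaBH(OAc)3 methylate N5 to (S)-5-methyl-4-phenyl-1,5-diazocan-2-one F4. The lactam N1–H is deprotonated (NaH, DMF) and alkylated with N-(4-bromobutyl)phthalimide to 2-{4-[(4S)-5-methyl-2-oxo-4-phenyl-1,5-diazocan-1-yl]butyl}isoindoline-1,3-dione F5. Hydrazine in ethanol (Ing–Manske cleavage) frees (4S)-1-(4-aminobutyl)-5-methyl-4-phenyl-1,5-diazocan-2-one F6. Benzoyl chloride with Et3N then gives 13.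

Step 1.
- **What may go wrong:** Intermolecular acylation may outrun closure of the four-membered ring, because the amine is unsubstituted and the amino acid dissolves only slowly.
- **Fallback:** It sets out from 1 and comes back at 3, and it replaces acid activation by a Breckpot-type cyclisation of an ester through a magnesium amide. SOCl2 in MeOH gives methyl (S)-3-amino-3-phenylpropanoate hydrochloride F7. TMSCl and Et3N give methyl (S)-3-phenyl-3-[(trimethylsilyl)amino]propanoate F8. t-BuMgCl removes the remaining N–H, and the amide closes onto the ester to give (S)-4-phenyl-1-(trimethylsilyl)azetidin-2-one F9. This loses silicon on aqueous NH4Cl work-up to give 3.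

Step 3.
- **What may go wrong:** The β-lactam may open under acid alongside acetal cleavage. The aldehyde may suffer retro-Michael fragmentation or self-condensation during isolation.
- **Fallback:** It sets out from 3 and comes back at 6, and it carries the aldehyde carbon as a terminal alkene that is released at neutral pH. Compound 3 is alkylated with 4-bromobut-1-ene (KOH, n-Bu4NBr, THF) to (S)-1-(but-3-en-1-yl)-4-phenylazetidin-2-one F10. Ozone in CH2Cl2 at −78 °C gives (4S)-4-phenyl-1-[2-(1,2,4-trioxolan-3-yl)ethyl]azetidin-2-one F11. Me2S reduces it to 6, which is taken into imine formation after evaporation.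

Further compounds
F1 | step 4 | (S)-1-(3-chloropropyl)-4-phenylazetidin-2-one | ClCCCN1C(=O)C[C@H]1c1ccccc1
F2 | step 4 | (S)-1-(3-aminopropyl)-4-phenylazetidin-2-one | NCCCN1C(=O)C[C@H]1c1ccccc1
F3 | step 4 | (S)-4-phenyl-1,5-diazocan-2-one | O=C1C[C@@H](c2ccccc2)NCCCN1
F4 | step 4 | (S)-5-methyl-4-phenyl-1,5-diazocan-2-one | CN1CCCNC(=O)C[C@H]1c1ccccc1
F5 | step 4 | 2-{4-[(4S)-5-methyl-2-oxo-4-phenyl-1,5-diazocan-1-yl]butyl}isoindoline-1,3-dione | CN1CCCN(CCCCN2C(=O)c3ccccc3C2=O)C(=O)C[C@H]1c1ccccc1
F6 | step 4 | (4S)-1-(4-aminobutyl)-5-methyl-4-phenyl-1,5-diazocan-2-one | CN1CCCN(CCCCN)C(=O)C[C@H]1c1ccccc1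
F7 | step 1 | methyl (S)-3-amino-3-phenylpropanoate hydrochloride | Cl.N[C@@H](CC(=O)OC)c1ccccc1
F8 | step 1 | methyl (S)-3-phenyl-3-[(trimethylsilyl)amino]propanoate | C[Si](C)(C)N[C@@H](CC(=O)OC)c1ccccc1
F9 | step 1 | (S)-4-phenyl-1-(trimethylsilyl)azetidin-2-one | C[Si](C)(C)N1C(=O)C[C@H]1c1ccccc1
F10 | step 3 | (S)-1-(but-3-en-1-yl)-4-phenylazetidin-2-one | C=CCCN1C(=O)C[C@H]1c1ccccc1
F11 | step 3 | (4S)-4-phenyl-1-[2-(1,2,4-trioxolan-3-yl)ethyl]azetidin-2-one | O=C1C[C@@H](c2ccccc2)N1CCC1OCOO1
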